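**Plan**
Numbering: ring C1 (ketone), C2 (methyl, oxirane), C3 (oxirane CH), C4 (CH2), C5 (CH with side chain), C6 (CH–O-acyl); side chain C7 (oxirane carbon), C8 (ketone), C9=C10, C11 (C–OOH).
Retrosynthesis cuts C11–OOH (ene reaction of a prenyl ketone), C10=C11 and C8–C9 (metathesis, allylation of a C8 aldehyde), the C7 oxirane, the ester and C6–O, the C2–C3 oxirane, then C1–C2 and C3–C4 together, and last C5–C7.
Enabling feature: C1(=O)/C2(Me)/C3(H) is a masked 2-methyl-2-enone, so the carbocycle is a four-carbon acyl–alkyl unit C1–C6–C5–C4 (a 3-substituted cyclobutanone, C5 being its C3) plus a two-carbon alkyne C2≡C3.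
Forward: acid → 3-alkenylcyclobutanone → nickel-catalysed alkyne insertion (ring) → C1 reduction, directed epoxidation, re-oxidation → C6 hydroxylation and acylation → C7 oxirane → C8–C11 chain → hydroperoxide.
Stereochemistry: C5 by enantiotopic C–C bond selection at a chiral nickel catalyst; the temporary C1–OH (cis to the C5 group) directs the C2–C3 oxirane; C6 by enolate oxidation anti to the C5 group and the oxirane; C7 by catalyst-controlled epoxidation; the E-alkene by the ene reaction.

Key step: step 4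

Remark: the enantiomers of the phosphoramidite (step 4) and of the prolinol catalyst (step 11) are to be chosen by establishing the sense of induction on a first run; the C8 carbinol formed by allylation is carried as an epimer mixture because it becomes a ketone.

Step 1
Reactants: 1 3-oxocyclobutane-1-carboxylic acid; 2 N-hydroxyphthalimide
Product: 3 1,3-dioxoisoindolin-2-yl 3-oxocyclobutane-1-carboxylate
Conditions: N,N'-diisopropylcarbodiimide, DMAP (cat.), CH2Cl2, rt
Reagents that add atoms: none
Why: Carbodiimide esterification gives the redox-active N-acyloxyphthalimide; no stereocentre is involved.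

Step 2
Reactants: 3 1,3-dioxoisoindolin-2-yl 3-oxocyclobutane-1-carboxylate; 4 2-bromo-3,3-diethoxyprop-1-ene
Product: 7 3-(3,3-diethoxyprop-1-en-2-yl)cyclobutan-1-one, via alkenyllithium 5 (not isolated), via alkenylzinc chloride 6 (not isolated)
Conditions: 4, n-BuLi, THF, −78 °C; ZnCl2; then 3, Ni(acac)2 (10 mol %), 2,2'-bipyridine (10 mol %), THF/DMF, rt
Reagents that add atoms: none
Why: Nickel-catalysed decarboxylative alkenylation of a redox-active ester: single-electron reduction releases CO2 and the 3-oxocyclobutyl radical, which is captured at nickel and coupled with the alkenylzinc reagent, the ketone being inert to organozinc halides; 7 is achiral (mirror plane through C1 and C3 of the four-membered ring).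

Step 3
Reactants: 8 prop-1-yn-1-ylmagnesium bromide; 9 benzyl(chloro)dimethylsilane
Product: 10 benzyldimethyl(prop-1-yn-1-yl)silane
Conditions: THF, 0 °C to rt
Reagents that add atoms: none
Why: Substitution at silicon by the alkynyl Grignard reagent; the benzyldimethylsilyl group is chosen because fluoride removes it from an alkene carbon under mild conditions.

Step 4
Reactants: 7 3-(3,3-diethoxyprop-1-en-2-yl)cyclobutan-1-one; 10 benzyldimethyl(prop-1-yn-1-yl)silane
Product: 12 (5R)-5-(3,3-diethoxyprop-1-en-2-yl)-2-methylcyclohex-2-en-1-one, via silyl enone 11 (not isolated)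
Conditions: Ni(cod)2 (10 mol %), BINOL-derived N,N-bis(1-phenylethyl)phosphoramidite (20 mol %; axis and both stereocentres of like configuration, the enantiomer that delivers the 5R enone 12), toluene, 80 °C, slow addition of 10; then TBAF, THF, 0 °C to rt
Reagents that add atoms: none
Why: Proposed new method: zerovalent nickel joins the C=O of 7 and alkyne 10 by oxidative cyclisation to a spiro oxanickelacyclopentene, the carbonyl carbon bonding to the methyl-bearing alkyne carbon because the bulky silyl-bearing carbon prefers the position on nickel, then strain release drives β-carbon elimination of one ring CH2 to nickel and C(sp2)–C(sp3) reductive elimination closes the ring. The closest known reaction type is the nickel/trialkylphosphine-catalysed insertion of internal alkynes into 3-substituted cyclobutanones (achiral), together with the enantioselective intramolecular alkene insertion into cyclobutanones under Ni(cod)2/chiral phosphoramidite catalysis; enantiotopic-bond selection in the intermolecular alkyne case is the untested element. The six-membered ring closes by reductive elimination from a seven-membered nickelacycle, a formal [4+2] ring expansion of the four-membered ketone by the two alkyne carbons. The only new stereocentre, C5, is set because the two C(O)–CH2 bonds of 7 are enantiotopic and the chiral ligand on nickel decides which one migrates in the β-carbon elimination. The step needs alkyne regioselectivity (silyl group), enantiotopic group selectivity (ligand) and chemoselectivity over alkyne oligomerisation and over the side-chain alkene and acetal (slow addition of 10; a 1,1-disubstituted alkene and an unactivated acetal bind zerovalent nickel poorly). Fluoride then cleaves the benzyl–silicon bond and protodesilylates the resulting fluorosilane, leaving hydrogen at C3.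

Step 5
Reactants: 12 (5R)-5-(3,3-diethoxyprop-1-en-2-yl)-2-methylcyclohex-2-en-1-one
Product: 13 (1R,5R)-5-(3,3-diethoxyprop-1-en-2-yl)-2-methylcyclohex-2-en-1-ol (OH cis to the C5 group)
Conditions: NaBH4, CeCl3·7H2O, EtOH, −40 °C
Reagents that add atoms: none
Why: Luche 1,2-reduction: axial hydride delivery to the half-chair enone gives the equatorial alcohol cis to the equatorial C5 substituent (new centre C1, substrate control), and ethanol as solvent leaves the diethyl acetal unchanged.

Step 6
Reactants: 13 (1R,5R)-5-(3,3-diethoxyprop-1-en-2-yl)-2-methylcyclohex-2-en-1-ol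
Product: 14 (1R,2R,4S,6S)-4-(3,3-diethoxyprop-1-en-2-yl)-1-methyl-7-oxabicyclo[4.1.0]heptan-2-ol (oxirane, OH and side chain all cis)
Conditions: VO(acac)2 (5 mol %), t-BuOOH (decane), CH2Cl2, 0 °C to rt
Reagents that add atoms: tert-butyl hydroperoxide, CC(C)(C)OO
Why: Hydroxyl-directed vanadium-catalysed epoxidation delivers oxygen to the C2=C3 face syn to the C1 hydroxyl (sets C2 and C3 cis to the C5 group), while the isolated 1,1-disubstituted alkene, which has no allylic hydroxyl, does not react.

Step 7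
Reactants: 14 (1R,2R,4S,6S)-4-(3,3-diethoxyprop-1-en-2-yl)-1-methyl-7-oxabicyclo[4.1.0]heptan-2-ol
Product: 15 (1S,4R,6S)-4-(3,3-diethoxyprop-1-en-2-yl)-1-methyl-7-oxabicyclo[4.1.0]heptan-2-one
Conditions: Dess–Martin periodinane, NaHCO3, CH2Cl2, 0 °C to rt
Reagents that add atoms: none
Why: Buffered Dess–Martin oxidation of the secondary alcohol returns the C1 ketone without touching oxirane, acetal or alkene.

Step 8
Reactants: 15 (1S,4R,6S)-4-(3,3-diethoxyprop-1-en-2-yl)-1-methyl-7-oxabicyclo[4.1.0]heptan-2-one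
Product: 16 (1S,3S,4S,6S)-4-(3,3-diethoxyprop-1-en-2-yl)-3-hydroxy-1-methyl-7-oxabicyclo[4.1.0]heptan-2-one
Conditions: KHMDS, THF, −78 °C; then 2-(phenylsulfonyl)-3-phenyloxaziridine; AcOH quench
Reagents that add atoms: 2-(phenylsulfonyl)-3-phenyloxaziridine, O=S(=O)(c1ccccc1)N1OC1c1ccccc1
Why: Oxidation of the potassium enolate (only C6 is enolisable) with an N-sulfonyloxaziridine; the oxidant approaches C6 anti to both the C5 group and the oxirane, giving the trans (equatorial) hydroxyl, which is also the thermodynamically preferred epimer.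

Step 9
Reactants: 16 (1S,3S,4S,6S)-4-(3,3-diethoxyprop-1-en-2-yl)-3-hydroxy-1-methyl-7-oxabicyclo[4.1.0]heptan-2-one; 17 3-methylbutanoyl chloride
Product: 18 (1S,3S,4S,6S)-4-(3,3-diethoxyprop-1-en-2-yl)-1-methyl-2-oxo-7-oxabicyclo[4.1.0]heptan-3-yl 3-methylbutanoate
Conditions: pyridine, DMAP (cat.), CH2Cl2, 0 °C
Reagents that add atoms: none
Why: Acylation of the secondary α-hydroxy ketone with the acid chloride under nucleophilic catalysis; no stereocentre is touched.

Step 10
Reactants: 18 (1S,3S,4S,6S)-4-(3,3-diethoxyprop-1-en-2-yl)-1-methyl-2-oxo-7-oxabicyclo[4.1.0]heptan-3-yl 3-methylbutanoate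
Product: 19 (1S,3S,4S,6S)-1-methyl-2-oxo-4-(3-oxoprop-1-en-2-yl)-7-oxabicyclo[4.1.0]heptan-3-yl 3-methylbutanoate
Conditions: PPTS (cat.), acetone/H2O, rt
Reagents that add atoms: water, O
Why: Mild acid-catalysed hydrolysis of the allylic acetal (stabilised oxocarbenium ion) frees the 2-substituted acrolein while the epoxy ketone and the ester survive.

Step 11
Reactants: 19 (1S,3S,4S,6S)-1-methyl-2-oxo-4-(3-oxoprop-1-en-2-yl)-7-oxabicyclo[4.1.0]heptan-3-yl 3-methylbutanoate
Product: 20 (1S,3S,4R,6S)-4-[(2S)-2-formyloxiran-2-yl]-1-methyl-2-oxo-7-oxabicyclo[4.1.0]heptan-3-yl 3-methylbutanoate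
Conditions: α,α-diphenylprolinol trimethylsilyl ether (10 mol %, enantiomer giving the drawn configuration at C7), 30% aq. H2O2, CH2Cl2, rt
Reagents that add atoms: hydrogen peroxide, OO
Why: Aminocatalytic nucleophilic epoxidation of an α-substituted acrolein: iminium activation, conjugate addition of H2O2 and ring closure of the enamine on the face left open by the diarylsilyloxymethyl group set the quaternary oxirane carbon C7 under catalyst control, and the ring ketone is not activated by the secondary amine.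

Step 12
Reactants: 20 (1S,3S,4R,6S)-4-[(2S)-2-formyloxiran-2-yl]-1-methyl-2-oxo-7-oxabicyclo[4.1.0]heptan-3-yl 3-methylbutanoate; 21 2-allyl-4,4,5,5-tetramethyl-1,3,2-dioxaborolane
Product: 22 (1S,3S,4R,6S)-4-[(2S)-2-(1-hydroxybut-3-en-1-yl)oxiran-2-yl]-1-methyl-2-oxo-7-oxabicyclo[4.1.0]heptan-3-yl 3-methylbutanoate (mixture of C8 epimers)
Conditions: CH2Cl2, rt; aq. NaHCO3 work-up
Reagents that add atoms: none
Why: Uncatalysed allylboration through a closed six-membered transition state reacts with the aldehyde only and leaves the hindered ring ketone, the ester and both oxiranes untouched; the new carbinol centre is not controlled and is removed in step 14.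

Step 13
Reactants: 22 (1S,3S,4R,6S)-4-[(2S)-2-(1-hydroxybut-3-en-1-yl)oxiran-2-yl]-1-methyl-2-oxo-7-oxabicyclo[4.1.0]heptan-3-yl 3-methylbutanoate; 23 2-methylbut-2-ene
Product: 24 (1S,3S,4R,6S)-4-[(2S)-2-(1-hydroxy-4-methylpent-3-en-1-yl)oxiran-2-yl]-1-methyl-2-oxo-7-oxabicyclo[4.1.0]heptan-3-yl 3-methylbutanoate (mixture of C8 epimers)
Conditions: second-generation Grubbs catalyst (5 mol %), 2-methylbut-2-ene/CH2Cl2, 40 °C
Reagents that add atoms: none
Why: Olefin cross-metathesis of the terminal alkene with excess 2-methylbut-2-ene exchanges =CH2 for =CMe2 (a standard route to a prenyl group), done at the alcohol stage so that no base-sensitive allyl ketone meets the ruthenium catalyst.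

Step 14
Reactants: 24 (1S,3S,4R,6S)-4-[(2S)-2-(1-hydroxy-4-methylpent-3-en-1-yl)oxiran-2-yl]-1-methyl-2-oxo-7-oxabicyclo[4.1.0]heptan-3-yl 3-methylbutanoate
Product: 25 (1S,3S,4R,6S)-1-methyl-4-[(2S)-2-(4-methylpent-3-enoyl)oxiran-2-yl]-2-oxo-7-oxabicyclo[4.1.0]heptan-3-yl 3-methylbutanoate
Conditions: Dess–Martin periodinane, NaHCO3, CH2Cl2, 0 °C
Reagents that add atoms: none
Why: Buffered Dess–Martin oxidation converts both C8 epimers into the single β,γ-unsaturated ketone without moving the trisubstituted alkene into conjugation.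

Step 15
Reactants: 25 (1S,3S,4R,6S)-1-methyl-4-[(2S)-2-(4-methylpent-3-enoyl)oxiran-2-yl]-2-oxo-7-oxabicyclo[4.1.0]heptan-3-yl 3-methylbutanoate
Product: 26 (1S,3S,4R,6S)-4-{(2S)-2-[(2E)-4-hydroperoxy-4-methylpent-2-enoyl]oxiran-2-yl}-1-methyl-2-oxo-7-oxabicyclo[4.1.0]heptan-3-yl 3-methylbutanoate (CNP0131119.2)
Conditions: O2, hν (visible), tetraphenylporphyrin (cat.), CH2Cl2, 0 °C
Reagents that add atoms: dioxygen, O=O
Why: Schenck ene reaction of singlet oxygen with the trisubstituted alkene: abstraction of a C9 hydrogen (on the more substituted side of the alkene, giving the conjugated enone) puts the hydroperoxide on the tertiary C11 and forms the C9=C10 bond trans; no stereocentre is created.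

**Compound list**
1 | 3-oxocyclobutane-1-carboxylic acid | O=C1CC(C(=O)O)C1 | starting material
2 | N-hydroxyphthalimide | O=C1N(O)C(=O)c2ccccc12 | starting material
3 | 1,3-dioxoisoindolin-2-yl 3-oxocyclobutane-1-carboxylate | O=C1CC(C(=O)ON2C(=O)c3ccccc3C2=O)C1 | intermediate
4 | 2-bromo-3,3-diethoxyprop-1-ene | C=C(Br)C(OCC)OCC | starting material
5 | (3,3-diethoxyprop-1-en-2-yl)lithium | [Li]C(=C)C(OCC)OCC | intermediate
6 | chloro(3,3-diethoxyprop-1-en-2-yl)zinc | Cl[Zn]C(=C)C(OCC)OCC | intermediate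
7 | 3-(3,3-diethoxyprop-1-en-2-yl)cyclobutan-1-one | O=C1CC(C(=C)C(OCC)OCC)C1 | intermediate
8 | prop-1-yn-1-ylmagnesium bromide | CC#C[Mg]Br | starting material
9 | benzyl(chloro)dimethylsilane | C[Si](C)(Cl)Cc1ccccc1 | starting material
10 | benzyldimethyl(prop-1-yn-1-yl)silane | CC#C[Si](C)(C)Cc1ccccc1 | intermediate
11 | (5S)-3-[benzyl(dimethyl)silyl]-5-(3,3-diethoxyprop-1-en-2-yl)-2-methylcyclohex-2-en-1-one | C1C(=O)C(C)=C([Si](C)(C)Cc2ccccc2)C[C@H]1C(=C)C(OCC)OCC | intermediate
12 | (5R)-5-(3,3-diethoxyprop-1-en-2-yl)-2-methylcyclohex-2-en-1-one | C1C(=O)C(C)=CC[C@H]1C(=C)C(OCC)OCC | intermediate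
13 | (1R,5R)-5-(3,3-diethoxyprop-1-en-2-yl)-2-methylcyclohex-2-en-1-ol | C1[C@@H](O)C(C)=CC[C@H]1C(=C)C(OCC)OCC | intermediate
14 | (1R,2R,4S,6S)-4-(3,3-diethoxyprop-1-en-2-yl)-1-methyl-7-oxabicyclo[4.1.0]heptan-2-ol | C1[C@@H](O)[C@@]2(C)O[C@H]2C[C@H]1C(=C)C(OCC)OCC | intermediate
15 | (1S,4R,6S)-4-(3,3-diethoxyprop-1-en-2-yl)-1-methyl-7-oxabicyclo[4.1.0]heptan-2-one | C1C(=O)[C@@]2(C)O[C@H]2C[C@H]1C(=C)C(OCC)OCC | intermediate
16 | (1S,3S,4S,6S)-4-(3,3-diethoxyprop-1-en-2-yl)-3-hydroxy-1-methyl-7-oxabicyclo[4.1.0]heptan-2-one | O[C@@H]1C(=O)[C@@]2(C)O[C@H]2C[C@H]1C(=C)C(OCC)OCC | intermediate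
17 | 3-methylbutanoyl chloride | CC(C)CC(=O)Cl | starting material
18 | (1S,3S,4S,6S)-4-(3,3-diethoxyprop-1-en-2-yl)-1-methyl-2-oxo-7-oxabicyclo[4.1.0]heptan-3-yl 3-methylbutanoate | CC(C)CC(=O)O[C@@H]1C(=O)[C@@]2(C)O[C@H]2C[C@H]1C(=C)C(OCC)OCC | intermediate
19 | (1S,3S,4S,6S)-1-methyl-2-oxo-4-(3-oxoprop-1-en-2-yl)-7-oxabicyclo[4.1.0]heptan-3-yl 3-methylbutanoate | CC(C)CC(=O)O[C@@H]1C(=O)[C@@]2(C)O[C@H]2C[C@H]1C(=C)C=O | intermediate
20 | (1S,3S,4R,6S)-4-[(2S)-2-formyloxiran-2-yl]-1-methyl-2-oxo-7-oxabicyclo[4.1.0]heptan-3-yl 3-methylbutanoate | CC(C)CC(=O)O[C@@H]1C(=O)[C@@]2(C)O[C@H]2C[C@H]1[C@@]1(C=O)CO1 | intermediate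
21 | 2-allyl-4,4,5,5-tetramethyl-1,3,2-dioxaborolane | C=CCB1OC(C)(C)C(C)(C)O1 | starting material
22 | (1S,3S,4R,6S)-4-[(2S)-2-(1-hydroxybut-3-en-1-yl)oxiran-2-yl]-1-methyl-2-oxo-7-oxabicyclo[4.1.0]heptan-3-yl 3-methylbutanoate, C8 epimers | CC(C)CC(=O)O[C@@H]1C(=O)[C@@]2(C)O[C@H]2C[C@H]1[C@@]1(C(O)CC=C)CO1 | intermediate
23 | 2-methylbut-2-ene | CC=C(C)C | starting material
24 | (1S,3S,4R,6S)-4-[(2S)-2-(1-hydroxy-4-methylpent-3-en-1-yl)oxiran-2-yl]-1-methyl-2-oxo-7-oxabicyclo[4.1.0]heptan-3-yl 3-methylbutanoate, C8 epimers | CC(C)CC(=O)O[C@@H]1C(=O)[C@@]2(C)O[C@H]2C[C@H]1[C@@]1(C(O)CC=C(C)C)CO1 | intermediate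
25 | (1S,3S,4R,6S)-1-methyl-4-[(2S)-2-(4-methylpent-3-enoyl)oxiran-2-yl]-2-oxo-7-oxabicyclo[4.1.0]heptan-3-yl 3-methylbutanoate | CC(C)CC(=O)O[C@@H]1C(=O)[C@@]2(C)O[C@H]2C[C@H]1[C@@]1(C(=O)CC=C(C)C)CO1 | intermediate
26 | (1S,3S,4R,6S)-4-{(2S)-2-[(2E)-4-hydroperoxy-4-methylpent-2-enoyl]oxiran-2-yl}-1-methyl-2-oxo-7-oxabicyclo[4.1.0]heptan-3-yl 3-methylbutanoate | CC(C)CC(=O)O[C@@H]1C(=O)[C@@]2(C)O[C@H]2C[C@H]1[C@@]1(C(=O)/C=C/C(C)(C)OO)CO1 | target

**Count**
Total steps: 15. Longest linear sequence: 14 steps (steps 1, 2 and 4 to 15, from 1 to 26); step 3 is a one-step side branch.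

**Steps most likely to fail**

Step 4 (the step that carries the label for a new method). The β-carbon elimination may not distinguish the two enantiotopic C(O)–CH2 bonds well enough, and insertion of the hindered silylalkyne may be slower than its oligomerisation at nickel. The fallback moves the source of chirality from the catalyst to a resolution and uses only established reactions. It sets out from 7 and 10: the known achiral conditions (Ni(cod)2, PCy3, toluene, 100 °C) should give the racemic silyl enone F1, and TBAF the racemic enone F2. Luche reduction (NaBH4, CeCl3·7H2O, EtOH) should give the racemic cis-alcohol F3. Lipase-catalysed acylation (Candida antarctica lipase B, vinyl acetate) is expected, by the usual empirical rule for secondary alcohols, to acetylate the (1R,5R)-enantiomer to the acetate F4, which is separated from the unreacted (1S,5S)-alcohol. Methanolysis (K2CO3, MeOH) then returns to the route at 13.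

Step 15. Singlet oxygen may abstract a methyl hydrogen instead of a C9 hydrogen, which would divert material to the regioisomeric secondary allylic hydroperoxide. The fallback brings the peroxide in as a preformed, protected unit and sets out from 20. Chemoselective vinylation of the aldehyde (vinyl bromide, CrCl2, catalytic NiCl2, DMF) should give the allylic alcohol F5, and Dess–Martin oxidation the vinyl ketone F6. Separately, 2-methylbut-3-en-2-ol with 50% H2O2 and catalytic H2SO4 should give 2-methylbut-3-en-2-yl hydroperoxide F7, which is masked with 2-methoxypropene and PPTS as the peroxyketal F8. Cross-metathesis of F6 with F8 (second-generation Hoveyda–Grubbs catalyst, CH2Cl2, 40 °C) should give the protected E-enone F9. AcOH/THF/H2O removes the ketal and arrives at 26.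

Step 11. Facial control in the enamine ring closure may be poor on an acrolein whose α-substituent is a branched ring carbon and which already carries four stereocentres (mismatched double differentiation). The fallback changes from aminocatalysis to a titanium-tartrate epoxidation of the allylic alcohol and sets out from 19. Aldehyde-selective reduction (NaBH4, EtOH/CH2Cl2, −78 °C) should give the allylic alcohol F10. Sharpless asymmetric epoxidation (Ti(OiPr)4, D-(−)-diethyl tartrate, t-BuOOH, 4 Å molecular sieves, CH2Cl2, −20 °C) should give the epoxy alcohol F11, with the face chosen as for (R)-2-methylglycidol from 2-methylprop-2-en-1-ol. Dess–Martin oxidation comes back to the route at 20.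

Further compounds
F1 | step 4 | racemic 3-[benzyl(dimethyl)silyl]-5-(3,3-diethoxyprop-1-en-2-yl)-2-methylcyclohex-2-en-1-one | CC1=C([Si](C)(C)Cc2ccccc2)CC(C(=C)C(OCC)OCC)CC1=O
F2 | step 4 | racemic 5-(3,3-diethoxyprop-1-en-2-yl)-2-methylcyclohex-2-en-1-one | CC1=CCC(C(=C)C(OCC)OCC)CC1=O
F3 | step 4 | racemic cis-5-(3,3-diethoxyprop-1-en-2-yl)-2-methylcyclohex-2-en-1-ol | CC1=CCC(C(=C)C(OCC)OCC)CC1O
F4 | step 4 | (1R,5R)-5-(3,3-diethoxyprop-1-en-2-yl)-2-methylcyclohex-2-en-1-yl acetate | C1[C@@H](OC(C)=O)C(C)=CC[C@H]1C(=C)C(OCC)OCC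
F5 | step 15 | (1S,3S,4R,6S)-4-[(2S)-2-(1-hydroxyprop-2-en-1-yl)oxiran-2-yl]-1-methyl-2-oxo-7-oxabicyclo[4.1.0]heptan-3-yl 3-methylbutanoate, C8 epimers | CC(C)CC(=O)O[C@@H]1C(=O)[C@@]2(C)O[C@H]2C[C@H]1[C@@]1(C(O)C=C)CO1
F6 | step 15 | (1S,3S,4R,6S)-4-[(2S)-2-acryloyloxiran-2-yl]-1-methyl-2-oxo-7-oxabicyclo[4.1.0]heptan-3-yl 3-methylbutanoate | CC(C)CC(=O)O[C@@H]1C(=O)[C@@]2(C)O[C@H]2C[C@H]1[C@@]1(C(=O)C=C)CO1
F7 | step 15 | 2-methylbut-3-en-2-yl hydroperoxide | C=CC(C)(C)OO
F8 | step 15 | 3-[(2-methoxypropan-2-yl)peroxy]-3-methylbut-1-ene | C=CC(C)(C)OOC(C)(C)OC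
F9 | step 15 | (1S,3S,4R,6S)-4-{(2S)-2-[(2E)-4-[(2-methoxypropan-2-yl)peroxy]-4-methylpent-2-enoyl]oxiran-2-yl}-1-methyl-2-oxo-7-oxabicyclo[4.1.0]heptan-3-yl 3-methylbutanoate | CC(C)CC(=O)O[C@@H]1C(=O)[C@@]2(C)O[C@H]2C[C@H]1[C@@]1(C(=O)/C=C/C(C)(C)OOC(C)(C)OC)CO1
F10 | step 11 | (1S,3S,4S,6S)-4-(3-hydroxyprop-1-en-2-yl)-1-methyl-2-oxo-7-oxabicyclo[4.1.0]heptan-3-yl 3-methylbutanoate | CC(C)CC(=O)O[C@@H]1C(=O)[C@@]2(C)O[C@H]2C[C@H]1C(=C)CO
F11 | step 11 | (1S,3S,4R,6S)-4-[(2R)-2-(hydroxymethyl)oxiran-2-yl]-1-methyl-2-oxo-7-oxabicyclo[4.1.0]heptan-3-yl 3-methylbutanoate | CC(C)CC(=O)O[C@@H]1C(=O)[C@@]2(C)O[C@H]2C[C@H]1[C@@]1(CO)CO1
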